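**Strategy.** The bicyclo[3.2.1]octane is unravelled at its six-membered ring C8–C9–C11–C12–C13–C14. Because the C11 oxygen sits two atoms from bridgehead C13, that ring can be read as a ring-expanded cyclopentanone: the precursor is a lactone-fused bicyclo[3.1.0]hexan-1-ol (cyclopentane C8–C9–C11–C13–C14, cyclopropane C11–C12–C13) carrying a propargyl group on C8. One-electron oxidation of the cyclopropanol cleaves the internal C11–C13 bond, which inserts C12 into the ring, unveils the C11 ketone and leaves a C13 radical that closes the D ring on the alkyne (C13–C16) and delivers the exo-methylene. The A-ring spirolactone comes from a titanocene epoxide–acrylate coupling; late allylic oxidation installs the enone.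

Key step: step 12

Remark: locants C1–C20 are those of the ent-kaurane skeleton of the target (C1 bears the ring-A acetate, C4 the gem-dimethyl group, C5 the C6H2OAc arm, C7 is the lactone carbonyl, C20 the lactone OCH2, C15 the ketone, C16=C17 the methylene).
Remark: in step 1 the ligand antipode meant is the one that delivers the (3R) product; the sense of induction is fixed by that choice.

Step 1
Reactants: 1 4,4-dimethylcyclohex-2-en-1-one
Product: 4 (3R)-3-ethenyl-4,4-dimethyl-2-methylidenecyclohexan-1-one, via Mannich base 2 (not isolated), via ammonium iodide 3 (not isolated)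
Conditions: CH2=CHMgBr, CuBr·SMe2 (5 mol %), Josiphos (6 mol %, whichever enantiomer leads to (3R)-4), t-BuOMe, −78 °C; then Me2N=CH2+ I−, THF, −78 → 0 °C; then MeI; aq. NaHCO3, rt
Reagents that add atoms: vinylmagnesium bromide C=C[Mg]Br; N,N-dimethylmethyleneiminium iodide (Eschenmoser's salt) C[N+](C)=C.[I-]
Why: Cu-catalysed enantioselective 1,4-addition of the Grignard reagent sets C5, the magnesium enolate is trapped regiospecifically at C10 in a Mannich reaction, and Hofmann-type elimination of the quaternised amine gives the exo-methylene ketone, which is used at once.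

Step 2
Reactants: 4 (3R)-3-ethenyl-4,4-dimethyl-2-methylidenecyclohexan-1-one
Product: 5 (1S,3R)-3-ethenyl-4,4-dimethyl-2-methylidenecyclohexan-1-ol (OH cis to vinyl)
Conditions: NaBH4, CeCl3·7H2O, MeOH, −78 °C
Reagents that add atoms: none
Why: Luche 1,2-reduction, in which hydride adds to the carbonyl face remote from the C5 vinyl group and so sets C1 cis to it.

Step 3
Reactants: 5 (1S,3R)-3-ethenyl-4,4-dimethyl-2-methylidenecyclohexan-1-ol
Product: 6 (3S,4S,8R)-8-ethenyl-7,7-dimethyl-1-oxaspiro[2.5]octan-4-ol (epoxide O cis to OH)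
Conditions: VO(acac)2 (2 mol %), t-BuOOH, CH2Cl2, 0 °C
Reagents that add atoms: tert-butyl hydroperoxide CC(C)(C)OO
Why: Hydroxyl-directed vanadium-catalysed epoxidation delivers oxygen to the allylic 1,1-disubstituted alkene syn to the C1 hydroxyl and leaves the remote vinyl group untouched; the spiro centre is erased again in step 6.

Step 4
Reactants: 6 (3S,4S,8R)-8-ethenyl-7,7-dimethyl-1-oxaspiro[2.5]octan-4-ol
Product: 8 (3S,4S,8S)-8-(hydroxymethyl)-7,7-dimethyl-1-oxaspiro[2.5]octan-4-ol, via epoxy aldehyde 7 (not isolated)
Conditions: O3, pyridine, CH2Cl2, −78 °C; then NaBH4, MeOH, −78 → 0 °C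
Reagents that add atoms: ozone [O-][O+]=O
Why: Pyridine-buffered ozonolysis cleaves the only remaining alkene to the C6 aldehyde, which borohydride reduces in the same flask before it can epimerise at C5 or open the neighbouring epoxide.

Step 5
Reactants: 8 (3S,4S,8S)-8-(hydroxymethyl)-7,7-dimethyl-1-oxaspiro[2.5]octan-4-ol
Product: 9 (3S,4S,8S)-4-(tert-butyldimethylsilyloxy)-8-[(tert-butyldimethylsilyloxy)methyl]-7,7-dimethyl-1-oxaspiro[2.5]octane
Conditions: TBSCl, imidazole, DMAP (cat.), DMF, 40 °C
Reagents that add atoms: tert-butyldimethylsilyl chloride CC(C)(C)[Si](C)(C)Cl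
Why: Silyl ether formation on both hydroxyls, needed so that only the C20 oxygen can lactonise in step 6; no stereocentre is touched.

Step 6
Reactants: 9 bis-TBS spiro-epoxide
Product: 10 (6S,7S,11R)-7-(tert-butyldimethylsilyloxy)-11-[(tert-butyldimethylsilyloxy)methyl]-10,10-dimethyl-2-oxaspiro[5.5]undecan-3-one (spirolactone; C9 trans to O1 and to C6)
Conditions: Cp2TiCl2 (20 mol %), Zn, 2,4,6-collidine·HCl, THF, rt
Reagents that add atoms: 2,2,2-trifluoroethyl acrylate C=CC(=O)OCC(F)(F)F
Why: Titanocene(III)-mediated reductive epoxide opening gives the tertiary C10 radical, Giese addition to the acrylate takes place on the ring face anti to the cis-disposed OTBS and CH2OTBS groups (sets C10), and the C20 oxygen lactonises onto the activated trifluoroethyl ester.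

Step 7
Reactants: 10 spirolactone
Product: 12 unsaturated spirolactone (C8=C9), via selenide 11 (not isolated)
Conditions: LDA, THF, −78 °C; PhSeBr; then H2O2, pyridine, CH2Cl2, 0 °C → rt
Reagents that add atoms: none
Why: α-Selenenylation of the lactone lithium enolate and selenoxide syn-elimination, for which only the C9 hydrogens are available, give the α,β-unsaturated δ-lactone.

Step 8
Reactants: 12 unsaturated spirolactone
Product: 14 C9 methyl ester (CO2Me on C9 cis to C1 across the lactone ring), via carboxylic acid 13 (not isolated)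
Conditions: HCO2K, 4CzIPN (2 mol %), methyl thioglycolate (10 mol %), DMSO, blue LEDs, rt; aq. HCl; then TMSCHN2, MeOH/PhMe, 0 °C
Reagents that add atoms: potassium formate [K+].[O-]C=O; (trimethylsilyl)diazomethane C[Si](C)(C)C=[N+]=[N-]
Why: Photocatalytic Giese-type hydrocarboxylation, in which the CO2 radical anion from formate adds to the β-carbon C9 on the lactone face next to C1–O and away from the bulkier C5 arm and gem-dimethyl flank (sets C9), thiol hydrogen transfer quenches the C8 radical, and the acid is esterified.

Step 9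
Reactants: 14 C9 methyl ester
Product: 15 C8-allyl lactone ester (C8 epimers; mainly allyl trans to CO2Me)
Conditions: LDA (1.05 equiv), THF, −78 °C; allyl bromide, −78 → −30 °C
Reagents that add atoms: allyl bromide C=CCBr
Why: Kinetic deprotonation at the unhindered lactone α-CH2 (C8) in preference to the neopentyl C9–H, then SN2 enolate allylation; the C8 configuration is of no consequence because it is erased in step 11.

Step 10
Reactants: 15 C8-allyl lactone ester
Product: 16 lactone-fused bicyclo[3.1.0]hexan-1-ol (C11 cyclopropanol; cyclopropane C11–C12–C13; C8–H)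
Conditions: Ti(OiPr)4 (1.2 equiv), c-C5H9MgCl (4 equiv, slow addition), THF, rt
Reagents that add atoms: none
Why: Intramolecular Kulinkovich cyclopropanation, in which the titanacyclopropane made from the cyclopentyl Grignard reagent exchanges onto the terminal alkene and adds to the ester five atoms away, while the lactone carbonyl is out of reach (it would need a four-membered ring); the cyclopropanol diastereomers are carried on together.

Step 11
Reactants: 16 lactone-fused bicyclo[3.1.0]hexan-1-ol
Product: 17 C8-propargyl cyclopropanol (propargyl cis to H9; five-membered ring cis-fused to the lactone)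
Conditions: LDA (2.2 equiv), THF/DMPU, −78 °C; propargyl bromide, −78 → −20 °C
Reagents that add atoms: propargyl bromide C#CCBr
Why: Angular alkylation of the lactone enolate (dianion with the lithium cyclopropoxide) on the face syn to H9, which keeps the carbocycle cis-fused and avoids the pseudo-axial C1 flank of the spiro ring, sets the C8 quaternary centre.

Step 12
Reactants: 17 C8-propargyl cyclopropanol
Product: 18 tetracyclic C11 ketone (bicyclo[3.2.1]octane with C16=C17 methylene; 1-OTBS and 6-OTBS)
Conditions: Mn(pic)3 (1.3 equiv), 1,4-cyclohexadiene (1.5 equiv), degassed DMF (0.01 M), 0 °C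
Reagents that add atoms: none
Why: Mn(III) binds the cyclopropanol and one-electron oxidation gives a cyclopropoxy radical whose β-scission cuts the internal C11–C13 bond, so the cyclopentane C8–C9–C11–C13–C14 becomes the cyclohexanone C8–C9–C11–C12–C13–C14 with the radical on C13. The closest known reaction type is the Mn(III)- or Fe(III)-mediated oxidative ring expansion of bicyclo[n.1.0]alkan-1-ols with capture of the β-keto radical by a tethered π-bond. The C13 radical closes the five-membered D ring in the 5-exo-dig mode on C16 of the propargyl group, and the vinyl radical takes a hydrogen atom from 1,4-cyclohexadiene to give the exo-methylene. C13 is the only new stereocentre and is fixed by the one-carbon tether C14 to the C8 centre set in step 11, because the bridge can only close cis; both cyclopropanol diastereomers of 17 converge on the same radical. The step needs cleavage of the internal and not the external cyclopropane bond, which is secured by formation of the secondary instead of the primary radical and by return of the external mode through the cyclopropoxy radical, and it needs ring closure to outrun hydrogen transfer to C13, which high dilution and the small amount of the diene secure.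

Step 13
Reactants: 18 tetracyclic C11 ketone
Product: 19 C1,C6-diol
Conditions: HF·pyridine, THF/pyridine, 0 °C → rt
Reagents that add atoms: none
Why: Fluoride-mediated cleavage of both silyl ethers under buffered conditions that leave the lactone, the ketone and the exo-methylene untouched.

Step 14
Reactants: 19 C1,C6-diol
Product: 20 C1,C6-diacetate
Conditions: Ac2O, pyridine, DMAP (cat.), CH2Cl2, rt
Reagents that add atoms: acetic anhydride CC(=O)OC(C)=O
Why: DMAP-catalysed acylation installs both acetates while C11 is still a ketone, so that the later C11 hydroxyl stays free.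

Step 15
Reactants: 20 C1,C6-diacetate
Product: 21 C11 alcohol (11-OH syn to the C15–C16 bridge and cis to H9)
Conditions: NaBH4, MeOH/THF, −40 °C
Reagents that add atoms: none
Why: Borohydride reduction in which hydride reaches C11 only from the face opposite the two-carbon bridge (equatorial attack on the bicyclo[3.2.1]octan-3-one), giving the axial alcohol and setting C11.

Step 16
Reactants: 21 C11 alcohol
Product: 22 C15 allylic alcohol (C15 epimer of no consequence)
Conditions: SeO2 (0.5 equiv), t-BuOOH, CH2Cl2, rt
Reagents that add atoms: tert-butyl hydroperoxide CC(C)(C)OO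
Why: Selenium dioxide allylic oxidation (ene reaction then [2,3]-shift) at C15, the only allylic methylene of the exo-methylene unit since C13 is a bridgehead.

Step 17
Reactants: 22 C15 allylic alcohol
Product: 23 Rabdosin B
Conditions: MnO2 (excess), CH2Cl2, rt
Reagents that add atoms: none
Why: Manganese dioxide oxidises only the allylic C15 alcohol to the α-methylene cyclopentanone and leaves the saturated C11 carbinol free.

**Compound list**

1 | 4,4-dimethylcyclohex-2-en-1-one | CC1(C)CCC(=O)C=C1 | starting material
2 | Mannich base: (3S)-2-[(dimethylamino)methyl]-3-ethenyl-4,4-dimethylcyclohexan-1-one (C2 epimers) | CN(C)CC1C(=O)CCC(C)(C)[C@H]1C=C | intermediate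
3 | ammonium iodide: N-methyl quaternary salt of 2 | C[N+](C)(C)CC1C(=O)CCC(C)(C)[C@H]1C=C.[I-] | intermediate
4 | (3R)-3-ethenyl-4,4-dimethyl-2-methylidenecyclohexan-1-one | C=C1C(=O)CCC(C)(C)[C@H]1C=C | intermediate
5 | (1S,3R)-3-ethenyl-4,4-dimethyl-2-methylidenecyclohexan-1-ol (OH cis to vinyl) | C=C1[C@@H](O)CCC(C)(C)[C@H]1C=C | intermediate
6 | (3S,4S,8R)-8-ethenyl-7,7-dimethyl-1-oxaspiro[2.5]octan-4-ol (epoxide O cis to OH) | C2[C@]1(O2)[C@@H](O)CCC(C)(C)[C@H]1C=C | intermediate
7 | epoxy aldehyde: C6 aldehyde corresponding to 8 | C2[C@]1(O2)[C@@H](O)CCC(C)(C)[C@H]1C=O | intermediate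
8 | (3S,4S,8S)-8-(hydroxymethyl)-7,7-dimethyl-1-oxaspiro[2.5]octan-4-ol | C2[C@]1(O2)[C@@H](O)CCC(C)(C)[C@H]1CO | intermediate
9 | (3S,4S,8S)-4-(tert-butyldimethylsilyloxy)-8-[(tert-butyldimethylsilyloxy)methyl]-7,7-dimethyl-1-oxaspiro[2.5]octane | C2[C@]1(O2)[C@@H](O[Si](C)(C)C(C)(C)C)CCC(C)(C)[C@H]1CO[Si](C)(C)C(C)(C)C | intermediate
10 | (6S,7S,11R)-7-(tert-butyldimethylsilyloxy)-11-[(tert-butyldimethylsilyloxy)methyl]-10,10-dimethyl-2-oxaspiro[5.5]undecan-3-one (C7/C8/C9/C10/C20 δ-lactone spiro at C10; C9 trans to O1 and C6) | O=C1CC[C@]2(CO1)[C@@H](O[Si](C)(C)C(C)(C)C)CCC(C)(C)[C@H]2CO[Si](C)(C)C(C)(C)C | intermediate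
11 | selenide: C8-phenylselanyl derivative of 10 (C8 epimers) | O=C1C([Se]c3ccccc3)C[C@]2(CO1)[C@@H](O[Si](C)(C)C(C)(C)C)CCC(C)(C)[C@H]2CO[Si](C)(C)C(C)(C)C | intermediate
12 | unsaturated spirolactone: C8=C9 dehydro derivative of 10 | O=C1C=C[C@]2(CO1)[C@@H](O[Si](C)(C)C(C)(C)C)CCC(C)(C)[C@H]2CO[Si](C)(C)C(C)(C)C | intermediate
13 | carboxylic acid: 10 bearing CO2H on C9, cis to C1 across the lactone ring (H9 on the C5 side) | OC(=O)[C@H]1[C@]2(COC(=O)C1)[C@@H](O[Si](C)(C)C(C)(C)C)CCC(C)(C)[C@H]2CO[Si](C)(C)C(C)(C)C | intermediate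
14 | methyl ester of 13 (C9 configured as in the target) | COC(=O)[C@H]1[C@]2(COC(=O)C1)[C@@H](O[Si](C)(C)C(C)(C)C)CCC(C)(C)[C@H]2CO[Si](C)(C)C(C)(C)C | intermediate
15 | C8-allyl derivative of 14 (C8 epimers) | COC(=O)[C@H]1[C@]2(COC(=O)C1CC=C)[C@@H](O[Si](C)(C)C(C)(C)C)CCC(C)(C)[C@H]2CO[Si](C)(C)C(C)(C)C | intermediate
16 | lactone-fused bicyclo[3.1.0]hexan-1-ol: C11(OH) bonded to C9, C12 and C13; C13–C14–C8 closes the five-membered ring (C8, C11, C13 unassigned; C9, C10, C1, C5 as in the target) | OC12CC1CC1[C@@H]2[C@]2(COC1=O)[C@@H](O[Si](C)(C)C(C)(C)C)CCC(C)(C)[C@H]2CO[Si](C)(C)C(C)(C)C | intermediate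
17 | C8-propargyl derivative of 16 (propargyl cis to H9, C8 as in the target; cyclopropanol diastereomers) | OC12CC1C[C@@]1(CC#C)[C@@H]2[C@]2(COC1=O)[C@@H](O[Si](C)(C)C(C)(C)C)CCC(C)(C)[C@H]2CO[Si](C)(C)C(C)(C)C | intermediate
18 | tetracyclic ketone: 11-oxo-15-deoxo skeleton of the target with 1-OTBS and 6-OTBS (C8, C9, C10, C13 as in the target) | C=C1C[C@]23C[C@H]1CC(=O)[C@H]2[C@]1(COC3=O)[C@@H](O[Si](C)(C)C(C)(C)C)CCC(C)(C)[C@H]1CO[Si](C)(C)C(C)(C)C | intermediate
19 | C1,C6-diol of 18 | C=C1C[C@]23C[C@H]1CC(=O)[C@H]2[C@]1(COC3=O)[C@@H](O)CCC(C)(C)[C@H]1CO | intermediate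
20 | C1,C6-diacetate of 19 | C=C1C[C@]23C[C@H]1CC(=O)[C@H]2[C@]1(COC3=O)[C@@H](OC(C)=O)CCC(C)(C)[C@H]1COC(C)=O | intermediate
21 | 15-deoxo-Rabdosin B (11-OH syn to the C15–C16 bridge) | C=C1C[C@]23C[C@H]1C[C@H](O)[C@H]2[C@]1(COC3=O)[C@@H](OC(C)=O)CCC(C)(C)[C@H]1COC(C)=O | intermediate
22 | 15-hydroxy-15-deoxo-Rabdosin B (C15 epimer unassigned) | C=C1C(O)[C@]23C[C@H]1C[C@H](O)[C@H]2[C@]1(COC3=O)[C@@H](OC(C)=O)CCC(C)(C)[C@H]1COC(C)=O | intermediate
23 | Rabdosin B | C=C1C(=O)[C@]23C[C@H]1C[C@H](O)[C@H]2[C@]1(COC3=O)[C@@H](OC(C)=O)CCC(C)(C)[C@H]1COC(C)=O | target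

**Step count and risks**

Total step count: 17. Longest linear sequence: 17 (fully linear from 1).

Three steps most likely to fail:

Step 12. The cyclopropoxy radical may open its external C11–C12 bond and the resulting primary radical may close 6-exo onto the alkyne, or the C13 radical may be reduced by hydrogen transfer before the D ring closes. The fallback separates ring expansion from D-ring closure and sets out from 17. Oxidation with FeCl3 (2.2 equiv, pyridine, DMF, 0 °C) performs the same ring expansion but traps the C13 radical by fast chlorine transfer, giving the β-chloro ketone F1. Sodium acetate in methanol eliminates HCl to the cyclohexenone F2 (C12=C13). Bu3SnH/AIBN in refluxing benzene adds a stannyl radical to the terminal alkyne, and the C16 vinyl radical closes 5-exo-trig onto C13 of the enone to give the vinylstannane F3. Protodestannylation with PPTS in CH2Cl2 returns to 18.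

Step 8. The CO2 radical anion may attack C9 on the other lactone face (poor facial selectivity), giving the C9 epimer. The fallback resets C9 by hydrogenation and sets out from 12. The epimeric ester obtained under the step 8 conditions, the C9-epimeric methyl ester F4, is selenenylated at C8 (LDA, PhSeBr) to the selenide F5 and oxidised with H2O2 to the unsaturated lactone ester F6 (C8=C9 bearing CO2Me on C9). Hydrogenation over Pd/C in EtOAc then delivers hydrogen to C9 from the very face the radical preferred, which places the ester on the C1 side, and returns to 14.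

Step 1. The hindered enone may give low enantioselectivity in the copper-catalysed vinyl addition, or the skipped dienone may isomerise during amine elimination. The fallback moves the enantiocontrol to an enzymatic kinetic resolution and sets out from 1. The same sequence without chiral ligand (CuI catalysis) gives the racemic Mannich base F7, the racemic ammonium iodide F8 and the racemic enone F9. Luche reduction gives the racemic cis-alcohol F10. Candida antarctica lipase B with vinyl acetate in hexane acylates the (1R,3S) enantiomer and leaves the (1S,3R) alcohol, which is separated and is 5, where the route is rejoined.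

Further compounds
F1 | step 12 | β-chloro ketone: ring-expanded 13-chloro-11-ketone with intact propargyl group | C#CC[C@]12CC(Cl)CC(=O)[C@H]1[C@]1(COC2=O)[C@@H](O[Si](C)(C)C(C)(C)C)CCC(C)(C)[C@H]1CO[Si](C)(C)C(C)(C)C
F2 | step 12 | cyclohexenone: C12=C13 enone with intact propargyl group | C#CC[C@]12CC=CC(=O)[C@H]1[C@]1(COC2=O)[C@@H](O[Si](C)(C)C(C)(C)C)CCC(C)(C)[C@H]1CO[Si](C)(C)C(C)(C)C
F3 | step 12 | vinylstannane: 17-(tributylstannyl) derivative of 18 | CCCC[Sn](CCCC)(CCCC)C=C1C[C@]23C[C@H]1CC(=O)[C@H]2[C@]1(COC3=O)[C@@H](O[Si](C)(C)C(C)(C)C)CCC(C)(C)[C@H]1CO[Si](C)(C)C(C)(C)C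
F4 | step 8 | C9-epimeric methyl ester (C9 epimer of 14) | COC(=O)[C@@H]1[C@]2(COC(=O)C1)[C@@H](O[Si](C)(C)C(C)(C)C)CCC(C)(C)[C@H]2CO[Si](C)(C)C(C)(C)C
F5 | step 8 | selenide: C8-phenylselanyl derivative of F4 | COC(=O)[C@@H]1[C@]2(COC(=O)C1[Se]c3ccccc3)[C@@H](O[Si](C)(C)C(C)(C)C)CCC(C)(C)[C@H]2CO[Si](C)(C)C(C)(C)C
F6 | step 8 | unsaturated lactone ester: C8=C9 with CO2Me on C9 | COC(=O)C1=CC(=O)OC[C@]12[C@@H](O[Si](C)(C)C(C)(C)C)CCC(C)(C)[C@H]2CO[Si](C)(C)C(C)(C)C
F7 | step 1 | racemic Mannich base (racemate of 2) | CN(C)CC1C(=O)CCC(C)(C)C1C=C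
F8 | step 1 | racemic ammonium iodide (racemate of 3) | C[N+](C)(C)CC1C(=O)CCC(C)(C)C1C=C.[I-]
F9 | step 1 | racemic enone (racemate of 4) | C=C1C(=O)CCC(C)(C)C1C=C
F10 | step 1 | racemic cis-alcohol (racemate of 5) | C=C1[C@@H](O)CCC(C)(C)[C@H]1C=C.C=C1[C@H](O)CCC(C)(C)[C@@H]1C=C
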